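**Retrosynthetic overview**
1. Target ⇐ desilylation and (E)-enol esterification of a C9 aldehyde; the 4‑OH is carried through that step as a TBS ether.
2. Ring B (dihydrofuran, formed second) ⇐ oxa‑Michael closure of the CH2OH group onto a dienone that is revealed by a rhenium‑oxo 1,3‑transposition of a tertiary allylic alcohol (sets C4 and C1).
3. Ring A (carbocycle, formed first) ⇐ ring‑closing metathesis of an allyl ketone onto a propenyl group, then Morita–Baylis–Hillman hydroxymethylation and acetylide addition.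
4. Key bond C6–C7 (quaternary next to tertiary) ⇐ Ireland–Claisen [3,3] rearrangement of an (S,Z)‑allylic ester, with chirality transferred from (S)‑but‑3‑yn‑2‑ol; the carbinol carbon and its methyl later leave as propene.

Assumption: C1–C7a are the locants of the 1,3,4,5,6,7‑hexahydro‑2‑benzofuran core of the target (O = position 2) and C8/C9 are the two side‑chain carbons on C7; (S)‑but‑3‑yn‑2‑ol is bought enantiopure and is the only source of chirality.

**Route**

Step 1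
Reactants: 1 (2S)-but-3-yn-2-ol; 2 5-bromo-2-methylpent-2-ene
Product: 3 (2S)-8-methylnon-7-en-3-yn-2-ol
Conditions: n-BuLi (2.1 equiv), THF/DMPU, −78 °C → rt; H2O
Reagents that add atoms: none
Why: SN2 C‑alkylation of the dilithio alkoxide–acetylide by the primary bromide leaves the purchased carbinol stereocentre untouched.

Step 2
Reactants: 3 (2S)-8-methylnon-7-en-3-yn-2-ol
Product: 4 (2S,3Z)-4,8-dimethylnona-3,7-dien-2-ol
Conditions: CH3MgBr (5 equiv), Fe(acac)3 (20 mol%), THF, −78 → 0 °C; aq NH4Cl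
Reagents that add atoms: methylmagnesium bromide, C[Mg]Br
Why: Alkoxide‑directed iron‑catalysed syn‑carbomagnesiation delivers CH3 to the distal alkyne carbon and, after protonation, gives the (Z)‑trisubstituted allylic alcohol with the carbinol centre unchanged.

Step 3
Reactants: 5 methyl 4,4-dimethoxybutanoate
Product: 6 4,4-dimethoxybutanoic acid
Conditions: LiOH, THF/H2O, rt; then dilute aq HCl to pH 4, 0 °C
Reagents that add atoms: lithium hydroxide, [Li+].[OH-]
Why: Saponification of the methyl ester with a cold, mild acidification that the dimethyl acetal survives.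

Step 4
Reactants: 4 (2S,3Z)-4,8-dimethylnona-3,7-dien-2-ol; 6 4,4-dimethoxybutanoic acid
Product: 7 (2S,3Z)-4,8-dimethylnona-3,7-dien-2-yl 4,4-dimethoxybutanoate
Conditions: N,N'-dicyclohexylcarbodiimide, DMAP (cat.), CH2Cl2, 0 °C → rt
Reagents that add atoms: none
Why: Steglich esterification acylates the oxygen without breaking the C–O bond, so the (S)‑configuration and the Z‑alkene are retained.

Step 5
Reactants: 7 (2S,3Z)-4,8-dimethylnona-3,7-dien-2-yl 4,4-dimethoxybutanoate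
Product: 10 (2R,3S,4E)-2-(2,2-dimethoxyethyl)-3-methyl-3-(4-methylpent-3-en-1-yl)hex-4-enoic acid, via silyl ketene acetal 8 (not isolated), via trimethylsilyl ester 9 (not isolated)
Conditions: LiN(i-Pr)2, THF, −78 °C; Me3SiCl/Et3N; −78 → 60 °C; H2O, pH 4–5 buffer
Reagents that add atoms: none
Why: Ireland–Claisen [3,3]‑sigmatropic rearrangement of the kinetic E(O)‑enolate through a chair transition state with the carbinol methyl equatorial (allylic strain from the Z‑substituent) transfers the (S)‑carbinol chirality to the new C6–C7 bond, setting the quaternary C6 and the adjacent C7 (2R,3S in the acid) and leaving an (E)‑propenyl group.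

Step 6
Reactants: 10 (2R,3S,4E)-2-(2,2-dimethoxyethyl)-3-methyl-3-(4-methylpent-3-en-1-yl)hex-4-enoic acid
Product: 12 (2R,3S,4E)-2-(2,2-dimethoxyethyl)-N-methoxy-N,3-dimethyl-3-(4-methylpent-3-en-1-yl)hex-4-enamide, via acyl imidazole 11 (not isolated)
Conditions: 1,1'-carbonyldiimidazole, CH2Cl2, rt; then MeNH(OMe)·HCl, rt → 40 °C
Reagents that add atoms: N,O-dimethylhydroxylamine hydrochloride, CNOC.Cl
Why: Activation as the acyl imidazole followed by aminolysis gives the Weinreb amide under near‑neutral conditions that spare the acetal and the α‑stereocentre.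

Step 7
Reactants: 12 (2R,3S,4E)-2-(2,2-dimethoxyethyl)-N-methoxy-N,3-dimethyl-3-(4-methylpent-3-en-1-yl)hex-4-enamide
Product: 13 (5R,6S,7E)-5-(2,2-dimethoxyethyl)-6-methyl-6-(4-methylpent-3-en-1-yl)nona-1,7-dien-4-one
Conditions: CH2=CHCH2MgBr (1.5 equiv), THF, −78 °C; cold aq NH4Cl
Reagents that add atoms: allylmagnesium bromide, C=CC[Mg]Br
Why: Weinreb ketone synthesis, in which the chelated tetrahedral adduct stops at mono‑addition and the cold quench releases the β,γ‑unsaturated ketone without conjugation or epimerisation.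

Step 8
Reactants: 13 (5R,6S,7E)-5-(2,2-dimethoxyethyl)-6-methyl-6-(4-methylpent-3-en-1-yl)nona-1,7-dien-4-one
Product: 15 (5S,6R)-6-(2,2-dimethoxyethyl)-5-methyl-5-(4-methylpent-3-en-1-yl)cyclohex-2-en-1-one, via β,γ-enone 14 (not isolated)
Conditions: second-generation Grubbs catalyst RuCl2(=CHPh)(H2IMes)(PCy3) (5 mol%), 1,4-benzoquinone (10 mol%), CH2Cl2 (5 mmol/L), 40 °C; then DBU (0.2 equiv), rt
Reagents that add atoms: none
Why: Ring‑closing metathesis of the allyl group onto the propenyl group closes ring A with loss of propene (the former carbinol carbon and its methyl), benzoquinone suppressing isomerisation of the allyl ketone, and catalytic DBU then moves the double bond into conjugation.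

Step 9
Reactants: 15 (5S,6R)-6-(2,2-dimethoxyethyl)-5-methyl-5-(4-methylpent-3-en-1-yl)cyclohex-2-en-1-one
Product: 16 (5S,6R)-6-(2,2-dimethoxyethyl)-2-(hydroxymethyl)-5-methyl-5-(4-methylpent-3-en-1-yl)cyclohex-2-en-1-one
Conditions: 37% aq HCHO, DMAP (0.3 equiv), THF/H2O, rt
Reagents that add atoms: formaldehyde, C=O
Why: Morita–Baylis–Hillman reaction, in which DMAP adds to the unsubstituted β‑carbon, the enolate traps formaldehyde and DMAP is expelled, placing C3 as CH2OH on the α‑carbon without touching the stereocentres.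

Step 10
Reactants: 17 4-(trimethylsilyl)but-3-yn-2-one
Product: 18 2-methyl-2-[(trimethylsilyl)ethynyl]-1,3-dioxolane
Conditions: Me3SiOCH2CH2OSiMe3, Me3SiOTf (cat.), CH2Cl2, −78 °C
Reagents that add atoms: 1,2-bis(trimethylsilyloxy)ethane, C[Si](C)(C)OCCO[Si](C)(C)C
Why: Noyori ketalisation masks the ketone as a dioxolane at low temperature, where conjugate addition to the silyl‑capped ynone does not compete.

Step 11
Reactants: 16 (5S,6R)-6-(2,2-dimethoxyethyl)-2-(hydroxymethyl)-5-methyl-5-(4-methylpent-3-en-1-yl)cyclohex-2-en-1-one; 18 2-methyl-2-[(trimethylsilyl)ethynyl]-1,3-dioxolane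
Product: 20 (1R,5S,6R)-6-(2,2-dimethoxyethyl)-2-(hydroxymethyl)-5-methyl-1-[(E)-2-(2-methyl-1,3-dioxolan-2-yl)ethenyl]-5-(4-methylpent-3-en-1-yl)cyclohex-2-en-1-ol, via propargylic diol 19 (not isolated)
Conditions: 18 (3 equiv), CH3Li·LiBr, THF, 0 °C → rt; add 16, −78 → 0 °C; then NaAlH2(OCH2CH2OCH3)2, THF, 0 °C → rt; aq NaOH
Reagents that add atoms: none
Why: The lithium acetylide adds 1,2 to the enone from the face opposite the C7 side chain (OH cis to that chain), and alkoxide‑directed trans‑hydroalumination of the resulting propargylic alkoxide gives the (E)‑alkene.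

Step 12
Reactants: 20 (1R,5S,6R)-6-(2,2-dimethoxyethyl)-2-(hydroxymethyl)-5-methyl-1-[(E)-2-(2-methyl-1,3-dioxolan-2-yl)ethenyl]-5-(4-methylpent-3-en-1-yl)cyclohex-2-en-1-ol
Product: 23 2-[(1S,4S,6S,7R)-4-hydroxy-6-methyl-6-(4-methylpent-3-en-1-yl)-1-(2-oxopropyl)-1,3,4,5,6,7-hexahydro-2-benzofuran-7-yl]acetaldehyde, via transposed diol 21 (not isolated), via dienone keto-aldehyde 22 (not isolated)
Conditions: Re2O7 (5 mol%), CH2Cl2, 0 °C → rt; then dilute aq HCl/THF, rt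
Reagents that add atoms: water, O
Why: A suprafacial rhenium‑oxo 1,3‑transposition ([3,3] shift of the perrhenate ester) moves the tertiary OH to C4 on the same face (4S, also the more stable pseudo‑equatorial alcohol) and makes the C3a=C7a bond, after which acid unmasks ketone and aldehyde and the primary alcohol closes ring B by a reversible oxa‑Michael addition that places the acetonyl group trans to the C7 side chain (1S).

Step 13
Reactants: 23 2-[(1S,4S,6S,7R)-4-hydroxy-6-methyl-6-(4-methylpent-3-en-1-yl)-1-(2-oxopropyl)-1,3,4,5,6,7-hexahydro-2-benzofuran-7-yl]acetaldehyde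
Product: 24 2-[(1S,4S,6S,7R)-4-[(tert-butyldimethylsilyl)oxy]-6-methyl-6-(4-methylpent-3-en-1-yl)-1-(2-oxopropyl)-1,3,4,5,6,7-hexahydro-2-benzofuran-7-yl]acetaldehyde
Conditions: TBSCl, imidazole, DMF, 0 °C → rt
Reagents that add atoms: tert-butyldimethylsilyl chloride, CC(C)(C)[Si](C)(C)Cl
Why: Imidazole‑promoted silylation of the only hydroxyl keeps the 4‑OH from being acylated in the next step.

Step 14
Reactants: 24 2-[(1S,4S,6S,7R)-4-[(tert-butyldimethylsilyl)oxy]-6-methyl-6-(4-methylpent-3-en-1-yl)-1-(2-oxopropyl)-1,3,4,5,6,7-hexahydro-2-benzofuran-7-yl]acetaldehyde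
Product: 25 (E)-2-[(1S,4S,6S,7R)-4-[(tert-butyldimethylsilyl)oxy]-6-methyl-6-(4-methylpent-3-en-1-yl)-1-(2-oxopropyl)-1,3,4,5,6,7-hexahydro-2-benzofuran-7-yl]ethenyl 3-methylbut-2-enoate
Conditions: (Me2C=CHCO)2O, Et3N, DMAP, CH2Cl2, rt
Reagents that add atoms: 3-methylbut-2-enoic anhydride, CC(C)=CC(=O)OC(=O)C=C(C)C
Why: Enol esterification, in which the aldehyde is enolised far more readily than the methyl ketone and O‑acylated by the anhydride, the bulky C7 substituent favouring the (E)‑enol ester (minor Z‑isomer removed by chromatography).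

Step 15
Reactants: 25 (E)-2-[(1S,4S,6S,7R)-4-[(tert-butyldimethylsilyl)oxy]-6-methyl-6-(4-methylpent-3-en-1-yl)-1-(2-oxopropyl)-1,3,4,5,6,7-hexahydro-2-benzofuran-7-yl]ethenyl 3-methylbut-2-enoate
Product: 26 (E)-2-[(1S,4S,6S,7R)-4-hydroxy-6-methyl-6-(4-methylpent-3-en-1-yl)-1-(2-oxopropyl)-1,3,4,5,6,7-hexahydro-2-benzofuran-7-yl]ethenyl 3-methylbut-2-enoate
Conditions: HF·pyridine, pyridine/THF, 0 °C → rt
Reagents that add atoms: none
Why: Buffered fluoride desilylation cleaves only the Si–O bond, leaving the enol ester, the β‑alkoxy ketone and all four stereocentres intact.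

**Compound list**

1 | (2S)-but-3-yn-2-ol | C[C@H](O)C#C | starting material
2 | 5-bromo-2-methylpent-2-ene | CC(C)=CCCBr | starting material
3 | (2S)-8-methylnon-7-en-3-yn-2-ol | C[C@H](O)C#CCCC=C(C)C | intermediate
4 | (2S,3Z)-4,8-dimethylnona-3,7-dien-2-ol | C[C@H](O)/C=C(/C)CCC=C(C)C | intermediate
5 | methyl 4,4-dimethoxybutanoate | COC(=O)CCC(OC)OC | starting material
6 | 4,4-dimethoxybutanoic acid | OC(=O)CCC(OC)OC | intermediate
7 | (2S,3Z)-4,8-dimethylnona-3,7-dien-2-yl 4,4-dimethoxybutanoate | C[C@H](OC(=O)CCC(OC)OC)/C=C(/C)CCC=C(C)C | intermediate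
8 | (1E)-4,4-dimethoxy-1-(trimethylsilyloxy)but-1-en-1-yl (2S,3Z)-4,8-dimethylnona-3,7-dien-2-yl ether (silyl ketene acetal; CH2CH(OMe)2 cis to the allyloxy oxygen) | COC(OC)C/C=C(/O[Si](C)(C)C)O[C@@H](C)/C=C(/C)CCC=C(C)C | intermediate
9 | trimethylsilyl (2R,3S,4E)-2-(2,2-dimethoxyethyl)-3-methyl-3-(4-methylpent-3-en-1-yl)hex-4-enoate | C[Si](C)(C)OC(=O)[C@H](CC(OC)OC)[C@@](C)(CCC=C(C)C)/C=C/C | intermediate
10 | (2R,3S,4E)-2-(2,2-dimethoxyethyl)-3-methyl-3-(4-methylpent-3-en-1-yl)hex-4-enoic acid | OC(=O)[C@H](CC(OC)OC)[C@@](C)(CCC=C(C)C)/C=C/C | intermediate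
11 | 1-[(2R,3S,4E)-2-(2,2-dimethoxyethyl)-3-methyl-3-(4-methylpent-3-en-1-yl)hex-4-enoyl]imidazole | O=C(n1ccnc1)[C@H](CC(OC)OC)[C@@](C)(CCC=C(C)C)/C=C/C | intermediate
12 | (2R,3S,4E)-2-(2,2-dimethoxyethyl)-N-methoxy-N,3-dimethyl-3-(4-methylpent-3-en-1-yl)hex-4-enamide | CON(C)C(=O)[C@H](CC(OC)OC)[C@@](C)(CCC=C(C)C)/C=C/C | intermediate
13 | (5R,6S,7E)-5-(2,2-dimethoxyethyl)-6-methyl-6-(4-methylpent-3-en-1-yl)nona-1,7-dien-4-one | C=CCC(=O)[C@H](CC(OC)OC)[C@@](C)(CCC=C(C)C)/C=C/C | intermediate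
14 | (5S,6R)-6-(2,2-dimethoxyethyl)-5-methyl-5-(4-methylpent-3-en-1-yl)cyclohex-3-en-1-one | O=C1CC=C[C@](C)(CCC=C(C)C)[C@H]1CC(OC)OC | intermediate
15 | (5S,6R)-6-(2,2-dimethoxyethyl)-5-methyl-5-(4-methylpent-3-en-1-yl)cyclohex-2-en-1-one | O=C1C=CC[C@](C)(CCC=C(C)C)[C@H]1CC(OC)OC | intermediate
16 | (5S,6R)-6-(2,2-dimethoxyethyl)-2-(hydroxymethyl)-5-methyl-5-(4-methylpent-3-en-1-yl)cyclohex-2-en-1-one | O=C1C(CO)=CC[C@](C)(CCC=C(C)C)[C@H]1CC(OC)OC | intermediate
17 | 4-(trimethylsilyl)but-3-yn-2-one | CC(=O)C#C[Si](C)(C)C | starting material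
18 | 2-methyl-2-[(trimethylsilyl)ethynyl]-1,3-dioxolane | CC1(C#C[Si](C)(C)C)OCCO1 | intermediate
19 | (1S,5S,6R)-6-(2,2-dimethoxyethyl)-2-(hydroxymethyl)-5-methyl-1-[(2-methyl-1,3-dioxolan-2-yl)ethynyl]-5-(4-methylpent-3-en-1-yl)cyclohex-2-en-1-ol | OCC1=CC[C@](C)(CCC=C(C)C)[C@@H](CC(OC)OC)[C@]1(O)C#CC2(C)OCCO2 | intermediate
20 | (1R,5S,6R)-6-(2,2-dimethoxyethyl)-2-(hydroxymethyl)-5-methyl-1-[(E)-2-(2-methyl-1,3-dioxolan-2-yl)ethenyl]-5-(4-methylpent-3-en-1-yl)cyclohex-2-en-1-ol | OCC1=CC[C@](C)(CCC=C(C)C)[C@@H](CC(OC)OC)[C@]1(O)/C=C/C2(C)OCCO2 | intermediate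
21 | (1S,4R,5S)-4-(2,2-dimethoxyethyl)-2-(hydroxymethyl)-5-methyl-3-[(E)-2-(2-methyl-1,3-dioxolan-2-yl)ethenyl]-5-(4-methylpent-3-en-1-yl)cyclohex-2-en-1-ol | OCC1=C(/C=C/C2(C)OCCO2)[C@H](CC(OC)OC)[C@@](C)(CCC=C(C)C)C[C@@H]1O | intermediate
22 | 2-[(1R,4S,6S)-4-hydroxy-3-(hydroxymethyl)-6-methyl-6-(4-methylpent-3-en-1-yl)-2-[(E)-3-oxobut-1-en-1-yl]cyclohex-2-en-1-yl]acetaldehyde | OCC1=C(/C=C/C(C)=O)[C@H](CC=O)[C@@](C)(CCC=C(C)C)C[C@@H]1O | intermediate
23 | 2-[(1S,4S,6S,7R)-4-hydroxy-6-methyl-6-(4-methylpent-3-en-1-yl)-1-(2-oxopropyl)-1,3,4,5,6,7-hexahydro-2-benzofuran-7-yl]acetaldehyde | CC(=O)C[C@@H]1OCC2=C1[C@H](CC=O)[C@@](C)(CCC=C(C)C)C[C@@H]2O | intermediate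
24 | 2-[(1S,4S,6S,7R)-4-[(tert-butyldimethylsilyl)oxy]-6-methyl-6-(4-methylpent-3-en-1-yl)-1-(2-oxopropyl)-1,3,4,5,6,7-hexahydro-2-benzofuran-7-yl]acetaldehyde | CC(=O)C[C@@H]1OCC2=C1[C@H](CC=O)[C@@](C)(CCC=C(C)C)C[C@@H]2O[Si](C)(C)C(C)(C)C | intermediate
25 | (E)-2-[(1S,4S,6S,7R)-4-[(tert-butyldimethylsilyl)oxy]-6-methyl-6-(4-methylpent-3-en-1-yl)-1-(2-oxopropyl)-1,3,4,5,6,7-hexahydro-2-benzofuran-7-yl]ethenyl 3-methylbut-2-enoate | CC(=O)C[C@@H]1OCC2=C1[C@H](/C=C/OC(=O)C=C(C)C)[C@@](C)(CCC=C(C)C)C[C@@H]2O[Si](C)(C)C(C)(C)C | intermediate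
26 | (E)-2-[(1S,4S,6S,7R)-4-hydroxy-6-methyl-6-(4-methylpent-3-en-1-yl)-1-(2-oxopropyl)-1,3,4,5,6,7-hexahydro-2-benzofuran-7-yl]ethenyl 3-methylbut-2-enoate (CNP0260614.2) | CC(=O)C[C@@H]1OCC2=C1[C@H](/C=C/OC(=O)C=C(C)C)[C@@](C)(CCC=C(C)C)C[C@@H]2O | target

**Step count and risks**

Total step count: 15 (13 in the main line plus the two one‑step preparations of 6 and 18).
Longest linear sequence: 13 steps (1, 2, 4–9, 11–15) from (2S)-but-3-yn-2-ol.

The three steps most likely to fail: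

Step 12 (transposition/oxa‑Michael cascade). The bis‑allylic tertiary alcohol may ionise, transpose the wrong way or eliminate, and the C4 and C1 configurations rest on conformational arguments. Fallback by oxidative transposition and reduction: starting from 20, the primary alcohol is silylated (TBSCl, imidazole) to (1R,5S,6R)-2-[(tert-butyldimethylsilyloxy)methyl]-6-(2,2-dimethoxyethyl)-5-methyl-1-[(E)-2-(2-methyl-1,3-dioxolan-2-yl)ethenyl]-5-(4-methylpent-3-en-1-yl)cyclohex-2-en-1-ol F7. Buffered pyridinium chlorochromate C5H5NH[CrO3Cl] (Babler–Dauben oxidative 1,3‑transposition) then gives the dienone (4R,5S)-2-[(tert-butyldimethylsilyloxy)methyl]-4-(2,2-dimethoxyethyl)-5-methyl-3-[(E)-2-(2-methyl-1,3-dioxolan-2-yl)ethenyl]-5-(4-methylpent-3-en-1-yl)cyclohex-2-en-1-one F8. The ketone is reduced under equilibrating Meerwein–Ponndorf–Verley conditions (Al(Oi-Pr)3, i-PrOH; the more stable pseudo‑equatorial 4S alcohol is expected, with Mitsunobu inversion in reserve) to (1S,4R,5S)-2-[(tert-butyldimethylsilyloxy)methyl]-4-(2,2-dimethoxyethyl)-5-methyl-3-[(E)-2-(2-methyl-1,3-dioxolan-2-yl)ethenyl]-5-(4-methylpent-3-en-1-yl)cyclohex-2-en-1-ol F9. Dilute aqueous HCl in THF removes the silyl group, ketal and acetal from F9 and allows the oxa‑Michael closure, passing through 22 and coming back to the route at 23.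

Step 8 (ring‑closing metathesis). The allyl ketone can chelate ruthenium or slip into conjugation (which would lead to a five‑membered ring), and the partner alkene sits on a quaternary carbon. Fallback by a redox detour that removes the ketone during metathesis: starting from 13, NaBH4 in MeOH gives (5R,6S,7E)-5-(2,2-dimethoxyethyl)-6-methyl-6-(4-methylpent-3-en-1-yl)nona-1,7-dien-4-ol F5 (the mixture of carbinol epimers does not matter). The same second-generation Grubbs catalyst closes ring A to (5S,6R)-6-(2,2-dimethoxyethyl)-5-methyl-5-(4-methylpent-3-en-1-yl)cyclohex-3-en-1-ol F6. Dess–Martin periodinane oxidation comes back to the route at 14, which DBU converts into 15 as in step 8.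

Step 2 (iron‑catalysed carbomagnesiation). It could stall or give reduced or regioisomeric alkenes. Fallback through the (E)‑alkene with inversion at the carbinol: starting from 3, trans‑hydroalumination and iodination (LiAlH4/NaOCH3, THF; then I2) gives (2S,3Z)-4-iodo-8-methylnona-3,7-dien-2-ol F1. Coupling with (CH3)2CuLi gives (2S,3E)-4,8-dimethylnona-3,7-dien-2-ol F2 with retention of alkene geometry. Mitsunobu esterification with 6 (PPh3, DIAD) inverts the carbinol to (2R,3E)-4,8-dimethylnona-3,7-dien-2-yl 4,4-dimethoxybutanoate F3. Ireland–Claisen rearrangement under Z(O)‑enolate conditions (LiN(i-Pr)2, THF/DMPU, Me3SiCl) proceeds through the silyl ketene acetal (1Z)-4,4-dimethoxy-1-(trimethylsilyloxy)but-1-en-1-yl (2R,3E)-4,8-dimethylnona-3,7-dien-2-yl ether F4 and the silyl ester 9, and comes back to the route at 10 with the same (2R,3S) configuration.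

**Further compounds**

F1 | step 2 | (2S,3Z)-4-iodo-8-methylnona-3,7-dien-2-ol | C[C@H](O)/C=C(\I)CCC=C(C)C
F2 | step 2 | (2S,3E)-4,8-dimethylnona-3,7-dien-2-ol | C[C@H](O)/C=C(\C)CCC=C(C)C
F3 | step 2 | (2R,3E)-4,8-dimethylnona-3,7-dien-2-yl 4,4-dimethoxybutanoate | C[C@@H](OC(=O)CCC(OC)OC)/C=C(\C)CCC=C(C)C
F4 | step 2 | (1Z)-4,4-dimethoxy-1-(trimethylsilyloxy)but-1-en-1-yl (2R,3E)-4,8-dimethylnona-3,7-dien-2-yl ether | COC(OC)C/C=C(\O[Si](C)(C)C)O[C@H](C)/C=C(\C)CCC=C(C)C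
F5 | step 8 | (5R,6S,7E)-5-(2,2-dimethoxyethyl)-6-methyl-6-(4-methylpent-3-en-1-yl)nona-1,7-dien-4-ol | C=CCC(O)[C@H](CC(OC)OC)[C@@](C)(CCC=C(C)C)/C=C/C
F6 | step 8 | (5S,6R)-6-(2,2-dimethoxyethyl)-5-methyl-5-(4-methylpent-3-en-1-yl)cyclohex-3-en-1-ol | OC1CC=C[C@](C)(CCC=C(C)C)[C@H]1CC(OC)OC
F7 | step 12 | (1R,5S,6R)-2-[(tert-butyldimethylsilyloxy)methyl]-6-(2,2-dimethoxyethyl)-5-methyl-1-[(E)-2-(2-methyl-1,3-dioxolan-2-yl)ethenyl]-5-(4-methylpent-3-en-1-yl)cyclohex-2-en-1-ol | CC(C)(C)[Si](C)(C)OCC1=CC[C@](C)(CCC=C(C)C)[C@@H](CC(OC)OC)[C@]1(O)/C=C/C2(C)OCCO2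
F8 | step 12 | (4R,5S)-2-[(tert-butyldimethylsilyloxy)methyl]-4-(2,2-dimethoxyethyl)-5-methyl-3-[(E)-2-(2-methyl-1,3-dioxolan-2-yl)ethenyl]-5-(4-methylpent-3-en-1-yl)cyclohex-2-en-1-one | CC(C)(C)[Si](C)(C)OCC1=C(/C=C/C2(C)OCCO2)[C@H](CC(OC)OC)[C@@](C)(CCC=C(C)C)CC1=O
F9 | step 12 | (1S,4R,5S)-2-[(tert-butyldimethylsilyloxy)methyl]-4-(2,2-dimethoxyethyl)-5-methyl-3-[(E)-2-(2-methyl-1,3-dioxolan-2-yl)ethenyl]-5-(4-methylpent-3-en-1-yl)cyclohex-2-en-1-ol | CC(C)(C)[Si](C)(C)OCC1=C(/C=C/C2(C)OCCO2)[C@H](CC(OC)OC)[C@@](C)(CCC=C(C)C)C[C@@H]1O
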